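## The problem

Compound 19 is a flavonol: benzene ring A is fused along C4a–C8a to 4-pyranone ring C, which carries the 4-methoxyphenyl ring B at C2 and a hydroxyl at C3. The molecule has no stereocenter and no configured double bond, so no center has to control another; the task is one of regiochemistry. Four oxygens of similar phenolic or enolic character must end in four different states: methyl ether at C4', free enol at C3, free chelated phenol at C5 and prenyl ether at C7. Classical flavonol syntheses begin with a symmetrical 1,3,5-trioxygenated benzene, so they must break symmetry first and finish with a partial alkylation of a polyphenol. The prenyl ether tolerates least: acids cleave or cyclise it, strong heating moves it to carbon by Claisen rearrangement and hydrogenation destroys it, while the 3-oxy-4-pyranone unit is sensitive to oxidants and to ultraviolet light. The feature that opens another approach lies in ring A: a hydroxyl at C5 peri to the C4 carbonyl, an oxygen at C7 meta to it, and hydrogen at C6 and C8. A vinylketene and a siloxyacetylene produce exactly this pattern if the vinyl group is the C4a=C8a bond of a pyranone that already carries ring B and O3. Such a pyranone, with oxygen next to the carbonyl, an arylated ring position and a one-carbon side chain at the future C8a, is a derivative of kojic acid 1.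

## Retrosynthesis

**O7–prenyl bond.** Target 19 is cut at the O7–CH2 bond to flavonol silyl ether 16 and prenyl bromide 17. Placing the allylic ether last keeps it out of every acidic, reductive and thermal step. Carrying it on the alkyne is excluded, because allyl alkynyl ethers undergo (3,3) rearrangement far below room temperature. Alkylating a free triol with excess base would leave the choice between O7 and O3 to chance. In 16 the silyl ether is a latent phenoxide: one equivalent of fluoride should set the anion free at O7 only, as salt 18, and no other base is present. The forward step must give O- and not C-alkylation, at O7 and not at O3.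

**O3–benzyl bond.** Compound 16 is cut at the benzylic C–O bond to benzyl ether 15. Benzyl is chosen for O3 because it survives carbonate, hexavalent chromium, acid chloride formation and acylation of a diazoalkane, and leaves under neutral hydrogenolysis that an aryl silyl ether tolerates. It must be removed before the prenyl group arrives. The forward step must spare the C2=C3 bond and the O–Si bond.

**Ring A (key disconnection).** Compound 15 is cut at C8–C8a, C7–C8, C5–C6 and C4a–C5 to diazo ketone 8 and siloxyalkyne 11. The neighbouring cut, closing ring C onto a preformed trioxygenated ring A, gives back the symmetry and differentiation problem. This cut instead delivers O5 as a free chelated phenol, O7 as a silyl ether and O3 as a benzyl ether in the ring-forming event itself. The precursors are a monocyclic pyranone and a two-carbon alkyne. The forward cascade runs through ketene 12, cyclobutenone 13 and dienylketene 14. It asks for a clean Wolff rearrangement, one regiochemistry in the ketene–alkyne addition and ring closure onto the pyranone CH position.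

**Diazoacetyl group.** Diazo ketone 8 is cut at the C(O)–CHN2 bond to acid chloride 7, which is traced through carboxylic acid 6 to primary alcohol 5. This uses the hydroxymethyl carbon of kojic acid as the future C5 and avoids any C–C bond formation on the pyranone ring. The forward steps are an oxidation, a chlorination and the acylation that opens an Arndt–Eistert sequence.

**C2–aryl bond.** Alcohol 5 is cut at the bond between the pyranone and ring B to bromide 3 and 4-methoxyphenylboronic acid 4. Building the pyranone around the aryl group would be longer, whereas the cross-coupling uses a commercial boronic acid and a vinylogous acyl bromide that should add readily to palladium. The forward step must proceed without hydrolytic loss of bromide.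

**C–Br and O–benzyl bonds.** Bromide 3 is cut to bromo enol 2 and then to kojic acid 1. Bromination comes first because the free enolic hydroxyl directs the electrophile to the adjacent ring carbon; after benzylation that activation is lost.

**Siloxyalkyne.** Alkyne 11 is cut at the O–Si bond to lithium ethynolate 10, which is traced to ethyl dibromoacetate 9 by loss of both bromines and of ethoxide. The silyl group must be bulky so that the ynolate is silylated on oxygen, and it must survive heating and hydrogenolysis but leave with fluoride; triisopropylsilyl meets all three demands.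

## Roads not taken

**Alternative 1:** Biomimetic folding of a polyketide chain. The cut is the C4a–C5 bond, which opens ring A into methyl (E)-9-(4-methoxyphenyl)-3,5,7-trioxonon-8-enoate A2. Forward, Mg(OCH3)2 in methanol would chelate the chain so that C6 attacks the ester carbon, and aromatisation would give (E)-2',4',6'-trihydroxy-4-methoxychalcone A1.
- Merits: the step mirrors the biosynthesis, uses cheap and harmless reagents, needs no light, diazo compound or organolithium, and forms all carbons and oxygens of ring A at once.
- Weak points: A2 must be assembled by polyanion acylations; it can also fold by aldol condensation, lactonise to a pyranone or act as a Michael acceptor. A1 is equally available from a single aldol condensation of two commercial aromatics, so the key step buys little. After A1, ring C must still be closed oxidatively with introduction of O3, and the Algar–Flynn–Oyamada oxidation tends to divert 6'-oxygenated 2'-hydroxychalcones to aurones. Three phenols, two of them equivalent, must then be told apart.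
- Comparison: Alternative 1 is better in safety and material cost. The chosen plan sets against this a ring-forming step that leaves ring C complete and O3, O5 and O7 in three different states, as in 15, so no oxidative cyclisation and no symmetry breaking follow.

**Alternative 2:** Aryne and acylketene annulation of ring C. The cut is at O1–C8a and C4–C4a. Forward, CsF would release 3,5-bis(benzyloxy)benzyne A6 from 3,5-bis(benzyloxy)-2-(trimethylsilyl)phenyl trifluoromethanesulfonate A4, while thermolysis of 5-(benzyloxy)-6-(4-methoxyphenyl)-2,2-dimethyl-4H-1,3-dioxin-4-one A5 would release 2-(benzyloxy)-3-(4-methoxyphenyl)-3-oxoprop-1-en-1-one A7. The ketone oxygen of A7 should add to the aryne carbon remote from the flanking benzyloxy group and the aryl anion should close onto the ketene carbon, giving 3,5,7-tris(benzyloxy)-2-(4-methoxyphenyl)-4H-chromen-4-one A3.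
- Merits: it is the most convergent of the plans, with two fragments of similar size and ring C, O3 and ring B all in place after one step. The regiochemistry follows the known preference of nucleophiles for the aryne carbon distal to an alkoxy group. No photochemistry is needed.
- Weak points: A4 and A5 each need several steps, and A4 starts from a symmetrical triphenol that must be desymmetrised. Two short-lived intermediates must be generated at matched rates by different triggers (fluoride, and heat above about 100 °C); acylketenes dimerise and arynes are trapped by adventitious nucleophiles. All three oxygens arrive as identical benzyl ethers, so hydrogenolysis gives 3,5,7-trihydroxy-2-(4-methoxyphenyl)-4H-chromen-4-one A8, which must be prenylated selectively at O7 with external base.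
- Comparison: Alternative 2 is more convergent and probably similar in length. The chosen plan sets against it one reactive intermediate under one trigger, a cheap ring C precursor, and oxygens that are differentiated by construction, with the O7 silyl group itself triggering the alkylation.

**Alternative 3:** Three-component carbonylative annulation. The cut is at C4a–C4, C4–C3 and O1–C2. Forward, 2-iodo-3,5-bis(methoxymethoxy)phenol A10, carbon monoxide A12 and 4-ethynylanisole A11 would combine under PdCl2(PPh3)2 in diethylamine by oxidative addition, CO insertion, acyl–alkynyl coupling and 6-endo oxa-Michael closure. The product would be 5,7-bis(methoxymethoxy)-2-(4-methoxyphenyl)-4H-chromen-4-one A9.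
- Merits: one step forms ring C with ring B attached, the palladium chemistry is robust, the alkyne is commercial, and no diazo compound or light is involved.
- Weak points: A9 has no oxygen at C3, so a late oxidation of an electron-rich flavone is required (epoxidation–rearrangement or C3 metalation–oxidation). A10 requires mono-iodination and twofold protection of a symmetrical triphenol, a statistical operation. The doubly ortho-substituted iodide is hindered, and 5-exo closure to an aurone competes. The two acetals leave together, so the selective O7 prenylation of triol A8 returns; removing them after prenylation would expose the prenyl ether to acid.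
- Comparison: in step count Alternative 3 is at least as good as the chosen plan (roughly seven steps against ten) and it is operationally simpler. The chosen plan sets against this that O3 is present from the first step, so no late C–H oxidation is needed, and that O5 and O7 are never equivalent.

Key step: step 8

Remark on the chemistry: the Wolff rearrangement is assumed to be driven through the long-wavelength n→π* band of diazo ketone 8 (about 440 nm), as in visible-light Wolff rearrangements of α-diazo ketones. Ultraviolet light is avoided because 3-alkoxy-2-aryl-4-pyranones and the corresponding chromones are photolabile.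

## Route

Step 1
Reactants: 1 kojic acid (5-hydroxy-2-(hydroxymethyl)-4H-pyran-4-one)
Product: 2 2-bromo-3-hydroxy-6-(hydroxymethyl)-4H-pyran-4-one (6-bromokojic acid)
Conditions: NBS, DMF, 0 °C to rt
Reagents that add atoms: N-bromosuccinimide, O=C1CCC(=O)N1Br
Why: Electrophilic bromination of the enol; the free hydroxyl directs the halogen to the adjacent unsubstituted ring carbon, the position at which kojic acid also reacts in Mannich and aldol reactions, and the primary alcohol is untouched.

Step 2
Reactants: 2 2-bromo-3-hydroxy-6-(hydroxymethyl)-4H-pyran-4-one
Product: 3 3-(benzyloxy)-2-bromo-6-(hydroxymethyl)-4H-pyran-4-one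
Conditions: BnBr, K2CO3, DMF, rt
Reagents that add atoms: benzyl bromide, BrCc1ccccc1
Why: Williamson etherification; carbonate deprotonates only the acidic enolic hydroxyl, the neutral primary alcohol does not compete, and the mild base avoids addition–elimination at the bromine-bearing carbon.

Step 3
Reactants: 3 3-(benzyloxy)-2-bromo-6-(hydroxymethyl)-4H-pyran-4-one; 4 4-methoxyphenylboronic acid
Product: 5 3-(benzyloxy)-6-(hydroxymethyl)-2-(4-methoxyphenyl)-4H-pyran-4-one
Conditions: Pd(PPh3)4 (5 mol %), Na2CO3, DME/H2O, 80 °C
Reagents that add atoms: none
Why: Suzuki–Miyaura coupling; the C–Br bond of 3 is that of a vinylogous acyl bromide and should add readily to zerovalent palladium, transmetalation and reductive elimination form the C2–aryl bond, and the free alcohol is tolerated.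

Step 4
Reactants: 5 3-(benzyloxy)-6-(hydroxymethyl)-2-(4-methoxyphenyl)-4H-pyran-4-one
Product: 6 5-(benzyloxy)-6-(4-methoxyphenyl)-4-oxo-4H-pyran-2-carboxylic acid
Conditions: CrO3, H2SO4, H2O, acetone, 0 °C to rt
Reagents that add atoms: water, O
Why: Jones oxidation of a primary alcohol through the aldehyde hydrate to the acid, the standard conversion of O-benzylkojic acid into its carboxylic acid; the benzyl ether, the anisole and the pyranone are stable to cold aqueous hexavalent chromium.

Step 5
Reactants: 6 5-(benzyloxy)-6-(4-methoxyphenyl)-4-oxo-4H-pyran-2-carboxylic acid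
Product: 7 5-(benzyloxy)-6-(4-methoxyphenyl)-4-oxo-4H-pyran-2-carbonyl chloride
Conditions: (COCl)2, DMF (cat.), CH2Cl2, 0 °C to rt
Reagents that add atoms: oxalyl chloride, ClC(=O)C(Cl)=O
Why: Acid chloride formation through the chloroiminium species generated from DMF and oxalyl chloride; the by-products are gases, so crude 7 is obtained by evaporation.

Step 6
Reactants: 7 5-(benzyloxy)-6-(4-methoxyphenyl)-4-oxo-4H-pyran-2-carbonyl chloride
Product: 8 3-(benzyloxy)-6-(diazoacetyl)-2-(4-methoxyphenyl)-4H-pyran-4-one
Conditions: CH2N2, Et3N, Et2O/THF, 0 °C
Reagents that add atoms: diazomethane, C=[N+]=[N-]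
Why: Acylation of diazomethane, the first stage of an Arndt–Eistert sequence; triethylamine takes up HCl so that no chloromethyl ketone forms, 7 has no α-hydrogen and cannot be turned into a ketene by the amine, and low temperature keeps the reagent away from the pyranone double bonds.

Step 7
Reactants: 9 ethyl dibromoacetate
Product: 11 (triisopropylsilyloxy)acetylene, via lithium ethynolate 10 (not isolated)
Conditions: t-BuLi (4 equiv), THF, −78 to 0 °C; then i-Pr3SiCl, −78 °C to rt
Reagents that add atoms: chlorotriisopropylsilane, CC(C)[Si](Cl)(C(C)C)C(C)C
Why: Double bromine–lithium exchange on the α,α-dibromo ester gives an ester dianion that expels lithium ethoxide to form the ynolate (ynolate synthesis from dibromo esters); the bulky chlorosilane silylates ynolates on oxygen, whereas small silyl chlorides attack carbon.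

Step 8
Reactants: 8 3-(benzyloxy)-6-(diazoacetyl)-2-(4-methoxyphenyl)-4H-pyran-4-one; 11 (triisopropylsilyloxy)acetylene
Product: 15 3-(benzyloxy)-5-hydroxy-2-(4-methoxyphenyl)-7-(triisopropylsilyloxy)-4H-chromen-4-one, via pyranonylketene 12 (not isolated), via siloxycyclobutenone 13 (not isolated), via dienylketene 14 (not isolated)
Conditions: 11 (1.5 equiv), hν (440 nm LEDs), ClCH2CH2Cl, rt, degassed; then 80 °C
Reagents that add atoms: none
Why: Light absorbed by the n→π* band of the diazo ketone expels N2 and triggers the Wolff rearrangement, in which the pyranonyl carbon migrates to the former diazo carbon and gives ketene 12 (the C8–C8a bond). Ketene 12 and the electron-rich alkyne 11 combine in a thermal (2+2) cycloaddition in which the nucleophilic CH terminus of 11 attacks the ketene carbonyl carbon (C5–C6) and the oxygen-bearing carbon bonds to the ketene α-carbon (C7–C8), giving cyclobutenone 13 with the siloxy group at its C3. At 80 °C 13 opens by reversible conrotatory four-electron electrocyclic cleavage to dienylketene 14; only the isomer with the ketene arm cis to the pyranone can go on, and the reversibility feeds all material through it. Ring A is closed by thermal disrotatory six-electron electrocyclization of 14 onto the CH carbon of the pyranone (C4a–C5), and tautomerization of the cyclohexadienone restores the pyranone conjugation and gives the phenol hydrogen-bonded to the C4 carbonyl. The closest known reaction type is the Danheiser benzannulation in its diazo ketone form, in which α,β-unsaturated and heteroaryl diazomethyl ketones and siloxyalkynes give resorcinol monosilyl ethers. No stereocenter is formed in 15; the sp3 carbon of 13 is transient and racemic. The regiochemistry of the (2+2) event, which puts oxygen at C7 and not at C6, is secured by the polarization of the siloxyalkyne, and the site of ring closure is secured by the substrate, since the other neighbour of the ketene-bearing carbon is the ring oxygen. Chemoselective excitation is secured by visible light, which the benzyloxypyranone and the product do not absorb, and the chelated 5-hydroxyl of 15 is a poor nucleophile toward ketenes 12 and 14, which limits ester by-products.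

Step 9
Reactants: 15 3-(benzyloxy)-5-hydroxy-2-(4-methoxyphenyl)-7-(triisopropylsilyloxy)-4H-chromen-4-one
Product: 16 3,5-dihydroxy-2-(4-methoxyphenyl)-7-(triisopropylsilyloxy)-4H-chromen-4-one
Conditions: H2 (1 atm), 10% Pd/C, EtOAc, rt
Reagents that add atoms: none
Why: Hydrogenolysis of the benzyl enol ether over palladium under neutral, aprotic conditions; the aryl silyl ether, the aryl methyl ether and the tetrasubstituted C2=C3 bond of the vinylogous ester are not reduced.

Step 10
Reactants: 16 3,5-dihydroxy-2-(4-methoxyphenyl)-7-(triisopropylsilyloxy)-4H-chromen-4-one; 17 prenyl bromide (1-bromo-3-methylbut-2-ene)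
Product: 19 3,5-dihydroxy-2-(4-methoxyphenyl)-7-[(3-methylbut-2-en-1-yl)oxy]-4H-chromen-4-one (target), via tetrabutylammonium 7-phenoxide 18 (not isolated)
Conditions: 17 (1.05 equiv), Bu4NF (1.0 equiv, slow addition), THF, 0 °C to rt
Reagents that add atoms: none
Why: One-pot fluoride desilylation and Williamson O-alkylation; one equivalent of fluoride breaks the aryl O–Si bond and leaves the only equivalent of base as phenoxide 18 at O7, the most acidic position (para to the carbonyl), and SN2 attack on the primary allylic bromide gives the ether while the chelated 5-OH and the less acidic, flanked 3-OH stay protonated.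

## Compound list

1 | kojic acid (5-hydroxy-2-(hydroxymethyl)-4H-pyran-4-one) | OCc1cc(=O)c(O)co1 | starting material
2 | 2-bromo-3-hydroxy-6-(hydroxymethyl)-4H-pyran-4-one | OCc1cc(=O)c(O)c(Br)o1 | intermediate
3 | 3-(benzyloxy)-2-bromo-6-(hydroxymethyl)-4H-pyran-4-one | OCc1cc(=O)c(OCc2ccccc2)c(Br)o1 | intermediate
4 | 4-methoxyphenylboronic acid | COc1ccc(B(O)O)cc1 | starting material
5 | 3-(benzyloxy)-6-(hydroxymethyl)-2-(4-methoxyphenyl)-4H-pyran-4-one | OCc1cc(=O)c(OCc2ccccc2)c(-c2ccc(OC)cc2)o1 | intermediate
6 | 5-(benzyloxy)-6-(4-methoxyphenyl)-4-oxo-4H-pyran-2-carboxylic acid | OC(=O)c1cc(=O)c(OCc2ccccc2)c(-c2ccc(OC)cc2)o1 | intermediate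
7 | 5-(benzyloxy)-6-(4-methoxyphenyl)-4-oxo-4H-pyran-2-carbonyl chloride | ClC(=O)c1cc(=O)c(OCc2ccccc2)c(-c2ccc(OC)cc2)o1 | intermediate
8 | 3-(benzyloxy)-6-(diazoacetyl)-2-(4-methoxyphenyl)-4H-pyran-4-one | [N-]=[N+]=CC(=O)c1cc(=O)c(OCc2ccccc2)c(-c2ccc(OC)cc2)o1 | intermediate
9 | ethyl dibromoacetate | CCOC(=O)C(Br)Br | starting material
10 | lithium ethynolate | [Li+].[O-]C#C | intermediate
11 | (triisopropylsilyloxy)acetylene | C#CO[Si](C(C)C)(C(C)C)C(C)C | intermediate
12 | 3-(benzyloxy)-2-(4-methoxyphenyl)-6-(2-oxoethenyl)-4H-pyran-4-one (pyranonylketene) | O=C=Cc1cc(=O)c(OCc2ccccc2)c(-c2ccc(OC)cc2)o1 | intermediate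
13 | 3-(benzyloxy)-2-(4-methoxyphenyl)-6-[4-oxo-2-(triisopropylsilyloxy)cyclobut-2-en-1-yl]-4H-pyran-4-one (racemic) | O=C1C=C(O[Si](C(C)C)(C(C)C)C(C)C)C1c1cc(=O)c(OCc2ccccc2)c(-c2ccc(OC)cc2)o1 | intermediate
14 | 3-(benzyloxy)-2-(4-methoxyphenyl)-6-[(1E)-4-oxo-2-(triisopropylsilyloxy)buta-1,3-dien-1-yl]-4H-pyran-4-one (ketene carbon cis to the pyranone) | O=C=C/C(O[Si](C(C)C)(C(C)C)C(C)C)=C\c1cc(=O)c(OCc2ccccc2)c(-c2ccc(OC)cc2)o1 | intermediate
15 | 3-(benzyloxy)-5-hydroxy-2-(4-methoxyphenyl)-7-(triisopropylsilyloxy)-4H-chromen-4-one | COc1ccc(-c2oc3cc(O[Si](C(C)C)(C(C)C)C(C)C)cc(O)c3c(=O)c2OCc2ccccc2)cc1 | intermediate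
16 | 3,5-dihydroxy-2-(4-methoxyphenyl)-7-(triisopropylsilyloxy)-4H-chromen-4-one | COc1ccc(-c2oc3cc(O[Si](C(C)C)(C(C)C)C(C)C)cc(O)c3c(=O)c2O)cc1 | intermediate
17 | prenyl bromide (1-bromo-3-methylbut-2-ene) | CC(C)=CCBr | starting material
18 | tetrabutylammonium 3,5-dihydroxy-2-(4-methoxyphenyl)-4-oxo-4H-chromen-7-olate | CCCC[N+](CCCC)(CCCC)CCCC.COc1ccc(-c2oc3cc([O-])cc(O)c3c(=O)c2O)cc1 | intermediate
19 | 3,5-dihydroxy-2-(4-methoxyphenyl)-7-[(3-methylbut-2-en-1-yl)oxy]-4H-chromen-4-one | COc1ccc(-c2oc3cc(OCC=C(C)C)cc(O)c3c(=O)c2O)cc1 | target

## Step count and uncertain steps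

Total: 10 steps. Longest linear sequence: 9 steps (steps 1–6 and 8–10, from 1 to 19); the alkyne branch (step 7) joins at step 8.

**Step 8 (key step).** The most likely failure is a slow six-electron closure, because it must interrupt the cyclic conjugation of the pyranone. Cyclobutenone 13 would then accumulate and ketenes 12 and 14 would be lost to dimerisation or to acylation of product phenol. A second risk is photodegradation if the pyranone chromophore competes for light. The fallback separates ketene formation from light and sets out from 8. Wolff rearrangement catalysed by AgO2CPh with Et3N in aqueous dioxane, without alkyne, would give 2-[5-(benzyloxy)-6-(4-methoxyphenyl)-4-oxo-4H-pyran-2-yl]acetic acid F1. Oxalyl chloride at 0 °C would convert it into 2-[5-(benzyloxy)-6-(4-methoxyphenyl)-4-oxo-4H-pyran-2-yl]acetyl chloride F2. Dehydrochlorination of F2 with triethylamine in the presence of 11 would generate ketene 12 in the dark and lead to cyclobutenone 13, where the fallback comes back to the route. Compound 13 could then be isolated and thermolysed on its own in toluene at 110 °C to 15. F1 is a vinylogous β-keto acid and would have to be kept cold to avoid decarboxylation.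

**Step 7.** The acidic C–H of 9 may be deprotonated in competition with bromine–lithium exchange, the ynolate may be silylated on carbon, and the small, volatile alkyne 11 may be lost on isolation. The fallback uses a heavier, C-silylated alkyne and sets out from 8. Commercial (trimethylsilyl)acetylene would be lithiated with n-BuLi, oxidised at carbon with lithium tert-butyl peroxide (LiOOt-Bu) and silylated on oxygen with i-Pr3SiOSO2CF3, giving 1-(triisopropylsilyloxy)-2-(trimethylsilyl)acetylene F3. Used with 8 under the conditions of step 8, F3 should give 3-(benzyloxy)-5-hydroxy-2-(4-methoxyphenyl)-7-(triisopropylsilyloxy)-6-(trimethylsilyl)-4H-chromen-4-one F4, since the silyl group sits on the nucleophilic alkyne carbon and ends at C6. Ipso-protodesilylation of this electron-rich aryl silane with CF3CO2H in CH2Cl2 at 0 °C comes back to the route at 15.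

**Step 10.** Site selectivity may be lost: proton transfer from the 3-hydroxyl to the O7 phenoxide would allow alkylation at O3 or twofold alkylation, and the ambident phenoxide may be alkylated at C6 or C8. The fallback blocks the other hydroxyls and alkylates a neutral phenol; it sets out from 16. Acetic anhydride, pyridine and DMAP would give 2-(4-methoxyphenyl)-4-oxo-7-(triisopropylsilyloxy)-4H-chromene-3,5-diyl diacetate F5. HF·pyridine would remove the silyl group without forming a phenoxide and give 7-hydroxy-2-(4-methoxyphenyl)-4-oxo-4H-chromene-3,5-diyl diacetate F6. Mitsunobu etherification with 3-methylbut-2-en-1-ol, PPh3 and diisopropyl azodicarboxylate would give 2-(4-methoxyphenyl)-7-[(3-methylbut-2-en-1-yl)oxy]-4-oxo-4H-chromene-3,5-diyl diacetate F7. Methanolysis with catalytic K2CO3, which the prenyl ether tolerates, comes back to the route at 19.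

**Step 6.** Chemoselectivity may fail: diazomethane can add to the electron-poor pyranone double bonds, liberated HCl can give the chloromethyl ketone, and 7 is easily hydrolysed. The fallback avoids diazomethane and sets out from 7. Negishi acylation with Zn(CH3)2 and catalytic Pd(PPh3)4 would give 6-acetyl-3-(benzyloxy)-2-(4-methoxyphenyl)-4H-pyran-4-one F8. Enolisation with LiN(SiMe3)2 at −78 °C and trifluoroacetylation with 2,2,2-trifluoroethyl trifluoroacetate would give 1-[5-(benzyloxy)-6-(4-methoxyphenyl)-4-oxo-4H-pyran-2-yl]-4,4,4-trifluorobutane-1,3-dione F9. Detrifluoroacetylative diazo transfer with methanesulfonyl azide, Et3N and water in acetonitrile comes back to the route at 8.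

## Further compounds

F1 | step 8 | 2-[5-(benzyloxy)-6-(4-methoxyphenyl)-4-oxo-4H-pyran-2-yl]acetic acid | OC(=O)Cc1cc(=O)c(OCc2ccccc2)c(-c2ccc(OC)cc2)o1
F2 | step 8 | 2-[5-(benzyloxy)-6-(4-methoxyphenyl)-4-oxo-4H-pyran-2-yl]acetyl chloride | ClC(=O)Cc1cc(=O)c(OCc2ccccc2)c(-c2ccc(OC)cc2)o1
F3 | step 7 | 1-(triisopropylsilyloxy)-2-(trimethylsilyl)acetylene | C[Si](C)(C)C#CO[Si](C(C)C)(C(C)C)C(C)C
F4 | step 7 | 3-(benzyloxy)-5-hydroxy-2-(4-methoxyphenyl)-7-(triisopropylsilyloxy)-6-(trimethylsilyl)-4H-chromen-4-one | COc1ccc(-c2oc3cc(O[Si](C(C)C)(C(C)C)C(C)C)c([Si](C)(C)C)c(O)c3c(=O)c2OCc2ccccc2)cc1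
F5 | step 10 | 2-(4-methoxyphenyl)-4-oxo-7-(triisopropylsilyloxy)-4H-chromene-3,5-diyl diacetate | COc1ccc(-c2oc3cc(O[Si](C(C)C)(C(C)C)C(C)C)cc(OC(C)=O)c3c(=O)c2OC(C)=O)cc1
F6 | step 10 | 7-hydroxy-2-(4-methoxyphenyl)-4-oxo-4H-chromene-3,5-diyl diacetate | COc1ccc(-c2oc3cc(O)cc(OC(C)=O)c3c(=O)c2OC(C)=O)cc1
F7 | step 10 | 2-(4-methoxyphenyl)-7-[(3-methylbut-2-en-1-yl)oxy]-4-oxo-4H-chromene-3,5-diyl diacetate | COc1ccc(-c2oc3cc(OCC=C(C)C)cc(OC(C)=O)c3c(=O)c2OC(C)=O)cc1
F8 | step 6 | 6-acetyl-3-(benzyloxy)-2-(4-methoxyphenyl)-4H-pyran-4-one | CC(=O)c1cc(=O)c(OCc2ccccc2)c(-c2ccc(OC)cc2)o1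
F9 | step 6 | 1-[5-(benzyloxy)-6-(4-methoxyphenyl)-4-oxo-4H-pyran-2-yl]-4,4,4-trifluorobutane-1,3-dione | O=C(CC(=O)C(F)(F)F)c1cc(=O)c(OCc2ccccc2)c(-c2ccc(OC)cc2)o1
A1 | alternative 1 | (E)-2',4',6'-trihydroxy-4-methoxychalcone | COc1ccc(/C=C/C(=O)c2c(O)cc(O)cc2O)cc1
A2 | alternative 1 | methyl (E)-9-(4-methoxyphenyl)-3,5,7-trioxonon-8-enoate | COC(=O)CC(=O)CC(=O)CC(=O)/C=C/c1ccc(OC)cc1
A3 | alternative 2 | 3,5,7-tris(benzyloxy)-2-(4-methoxyphenyl)-4H-chromen-4-one | COc1ccc(-c2oc3cc(OCc4ccccc4)cc(OCc4ccccc4)c3c(=O)c2OCc2ccccc2)cc1
A4 | alternative 2 | 3,5-bis(benzyloxy)-2-(trimethylsilyl)phenyl trifluoromethanesulfonate | C[Si](C)(C)c1c(OCc2ccccc2)cc(OCc2ccccc2)cc1OS(=O)(=O)C(F)(F)F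
A5 | alternative 2 | 5-(benzyloxy)-6-(4-methoxyphenyl)-2,2-dimethyl-4H-1,3-dioxin-4-one | COc1ccc(C2=C(OCc3ccccc3)C(=O)OC(C)(C)O2)cc1
A6 | alternative 2 | 3,5-bis(benzyloxy)benzyne | O(Cc1ccccc1)C1=CC(OCc2ccccc2)=CC#C1
A7 | alternative 2 | 2-(benzyloxy)-3-(4-methoxyphenyl)-3-oxoprop-1-en-1-one | O=C=C(OCc1ccccc1)C(=O)c1ccc(OC)cc1
A8 | alternative 2 | 3,5,7-trihydroxy-2-(4-methoxyphenyl)-4H-chromen-4-one | COc1ccc(-c2oc3cc(O)cc(O)c3c(=O)c2O)cc1
A9 | alternative 3 | 5,7-bis(methoxymethoxy)-2-(4-methoxyphenyl)-4H-chromen-4-one | COCOc1cc(OCOC)c2c(=O)cc(-c3ccc(OC)cc3)oc2c1
A10 | alternative 3 | 2-iodo-3,5-bis(methoxymethoxy)phenol | Oc1cc(OCOC)cc(OCOC)c1I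
A11 | alternative 3 | 4-ethynylanisole | C#Cc1ccc(OC)cc1
A12 | alternative 3 | carbon monoxide | [C-]#[O+]
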